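## Analysis of the target

The target (19) is a chamigrane, a spiro[5.5]undecane. Chamigrene numbering is used throughout: ring B is C1H2–C2H(Br)–C3(Cl)(C15H3)–C4H2–C5H2–C6, ring A is C6–C7(C14H3)=C8H–C9H2–C10H(Br)–C11(C12H3)(C13H3), and C6 is the spiro atom. There are four stereocentres, (2R,3R,6R,10S). Br-2 and Cl-3 are trans and both equatorial in the chair of ring B that keeps C11 equatorial and C7 axial; Br-2 is cis to C11, Cl-3 is cis to C7, and on ring A the equatorial Br-10 is cis to C1. C6 is quaternary, lies next to the quaternary C11, and is stereogenic only because the two arms of ring B differ at the remote C2/C3. The array Br–C10–C11(Me)2–C6–C7(Me)=C8 in ring A is the signature of a bromonium-triggered six-ring closure of a 1,5-diene, and the C2-Br/C3-Cl pair is the Markovnikov anti adduct of BrCl to a C2=C3 alkene. Sensitive groups are the tertiary C3–Cl with its vicinal bromide (ionisation, elimination), the neopentyl-type secondary bromide at C10 (not accessible by substitution), and the C7=C8 alkene beside a spiro centre (cation rearrangements); there is no heteroatom handle. The hard points are the C6–C11 bond between two fully substituted carbons, the absolute configuration of C10, and the fact that a spiro-locked ring B cannot adopt the diaxial C2-Br/C3-Cl arrangement (Br would be syn-axial to C11), so the halogens must enter by a path that gives the diequatorial adduct.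

## Retrosynthetic reasoning

**C2–Br and C3–Cl (19 ⇒ 18).** The ring-B halogens are removed first because the tertiary chloride is the most fragile part of 19 and the pair is the anti, Markovnikov adduct of bromine chloride to the C2=C3 alkene of 18. The forward step must choose C2=C3 over C7=C8 (shielded by C6 and C11), put Br on C2 and Cl on C3, and use the right face. Ring B of 18 should rest in the half-chair with C11 pseudo-equatorial and C7 pseudo-axial, with C14 leaning over the ring; the electrophile then comes from the face opposite C7 and chloride closes on C3 from the C7 side.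

**C3–C15 and C2=C3 (18 ⇒ 17 ⇒ 15).** The methyl group is cut from enol triflate 17, which is traced to ketone 15. In 15 the two arms of ring B are identical and C6 is not a stereocentre. The C6 configuration thus becomes a choice between the two α-methylene groups of a 4,4-disubstituted cyclohexanone, which a chiral lithium amide can make under reagent control.

**C6–C11 and ring A (15 ⇒ 14 ⇒ 13), the key disconnection.** Ring A is cut at the bond between the two fully substituted carbons, with C7=C8 read as proton loss from a C7 cation; this copies the presumed bisabolane-to-chamigrane biosynthesis. Precursor 13 stores the C10=C11 alkene as an enantioenriched vicinal bromochloride. One operation then makes the hardest bond, ring A, the spiro atom and C7=C8, and fixes C10. Because ring B of 13 is symmetric, its tetrasubstituted C6=C7 alkene has no geometrical isomers, which removes the problem that defeats halogenated bisabolene precursors.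

**C6=C7 (13 ⇒ 12 ⇒ 10 + 7).** The tetrasubstituted alkene is cut through spiro-β-lactone 12 into ring-B thioester 10 and methyl ketone 7. This places the double bond unambiguously and uses no phosphorus ylide or low-valent metal that would eliminate or reduce the bromochloride.

**C8–C9 and the bromochloride (7 ⇒ 5 ⇒ 3 + 4; 3 ⇒ 2 ⇒ 1).** Ketone 7 comes from alkene 5 by oxidative cleavage, and 5 from triflate 3 and the symmetric allyl nucleophile 4, so no α/γ question arises. Triflate 3 comes from alcohol 2, the catalytic enantioselective bromochlorination product of prenol (1). This is the only way used here to make the C10–Br stereocentre, by adding Br+ to an alkene rather than by substitution.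

**Thioester (10 ⇒ 8 + 9).** Thioester 10 is made from the commercial ketal acid 8 and benzenethiol 9.

## Alternatives that were turned down

**Alternative 1:** the textbook spiroannulation. Ring B is cut at C1–C6 and C4–C5: a Diels–Alder reaction of the exocyclic enone A1 with the diene A2 would give spiro ketone A3 ("para" orientation), followed by conversion of the C7 ketone into C7(Me)=C8 and bromochlorination. It was turned down for these reasons:
- Both faces of the exocyclic alkene of A1 are flanked by the C11 gem-dimethyl group, and the only differentiating element, Br-10, is 1,3-remote, so facial control at C6 would be weak.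
- A1 needs its own enantioselective synthesis of the C10 bromide, which means a bromonium cyclisation anyway, followed by α-methylenation at the more hindered α-carbon.
- α-Methylene ketones of this kind dimerise by hetero-Diels–Alder reaction.
- The route is not shorter, and the ring-B halogens are no easier.

**Alternative 2:** C6 set by catalysis, ring B closed by metathesis. Ring B is cut at C2=C3: a palladium-catalysed enantioselective decarboxylative allylic alkylation would give the α-quaternary vinylogous ester A4, and ring-closing metathesis (second-generation Grubbs catalyst) would give spirocycle A5. This fixes C6 well, but C10 is left as a CH2 group next to C11. Bromine can only be brought there through a C9 carbonyl (α-bromination) that must then be removed β to the new bromide. That costs several steps with elimination risk, makes C10 depend on a substrate-controlled bromination, and the whole sequence is clearly longer.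

**Alternative 3:** both halonium events before ring A closes. Ionisation of the doubly halogenated (E)-bisabolene-type precursor A6 would give 19 in one step and set C6 and C10 relative to C2/C3, with ring B halogenated while still flexible. It was turned down because the required E geometry of the C6=C7 alkene differs from Z only in substituents three bonds away (C2/C3). No olefination can tell the two arms of ring B apart, and each geometrical isomer leads to a different C6 epimer. In addition, A6 has two β-bromo tertiary chlorides that can both ionise, and enolate-based olefinations fail with a γ-bromide on ring B (cyclopropane closure).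

Key step: step 8

Remark: the ligand antipode in step 1 and the amide antipode in step 9 are taken to be those that give (2S)-2 and (6R)-17; both antipodes of each are available.

## Route

Step 1
Reactants: 1 3-methylbut-2-en-1-ol (prenol)
Product: 2 (2S)-2-bromo-3-chloro-3-methylbutan-1-ol
Conditions: NBS, ClTi(OiPr)3, chiral tridentate Schiff-base diol ligand (N-salicylidene 2-amino-1,1-diarylalkanol type, cat.), hexanes, −20 °C
Reagents that add atoms: N-bromosuccinimide, O=C1CCC(=O)N1Br; chlorotitanium triisopropoxide, CC(C)O[Ti](Cl)(OC(C)C)OC(C)C
Why: Catalytic enantioselective bromochlorination of an allylic alcohol: the alcohol binds titanium, NBS delivers Br+ to the alkene face chosen by the ligand, and chloride passes from titanium to the tertiary carbon anti to bromine (Markovnikov). The stereocentre C2 of 2 (later C10) is set by the catalyst; C3 is not stereogenic.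

Step 2
Reactants: 2 (2S)-2-bromo-3-chloro-3-methylbutan-1-ol
Product: 3 (2S)-2-bromo-3-chloro-3-methylbutyl trifluoromethanesulfonate
Conditions: Tf2O, 2,6-lutidine, CH2Cl2, −78 °C; used at once
Reagents that add atoms: trifluoromethanesulfonic anhydride, O=S(=O)(OS(=O)(=O)C(F)(F)F)C(F)(F)F
Why: O-Sulfonylation of the primary alcohol with a hindered base at low temperature; the stereocentre is untouched, and immediate use avoids participation of the neighbouring bromine.

Step 3
Reactants: 3 (2S)-2-bromo-3-chloro-3-methylbutyl trifluoromethanesulfonate; 4 2-methylallylmagnesium chloride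
Product: 5 (5S)-5-bromo-6-chloro-2,6-dimethylhept-1-ene
Conditions: CH2=C(Me)CH2MgCl, Li2CuCl4 (cat.), THF, −78 to −40 °C
Reagents that add atoms: none
Why: Copper-catalysed sp3–sp3 coupling of a primary alkyl triflate with a Grignard reagent (Kochi-type); the 2-methylallyl nucleophile is symmetric, so there is no α/γ ambiguity, and at −78 °C triflate displacement outruns attack on C–Br or C–Cl. The C–Br stereocentre is adjacent to the reacting carbon but not part of it.

Step 4
Reactants: 5 (5S)-5-bromo-6-chloro-2,6-dimethylhept-1-ene
Product: 7 (5S)-5-bromo-6-chloro-6-methylheptan-2-one, via ozonide 6 (not isolated)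
Conditions: O3, CH2Cl2, −78 °C; then Me2S, −78 °C to rt
Reagents that add atoms: ozone, [O-][O+]=O
Why: Ozonolysis of the 1,1-disubstituted alkene with reductive work-up unmasks the C7 methyl ketone; alkyl bromide and chloride are inert to ozone, and no base is present that could close a cyclopropane from the γ-bromo ketone.

Step 5
Reactants: 8 1,4-dioxaspiro[4.5]decane-8-carboxylic acid; 9 benzenethiol
Product: 10 S-phenyl 1,4-dioxaspiro[4.5]decane-8-carbothioate
Conditions: DCC, DMAP (cat.), CH2Cl2, 0 °C to rt
Reagents that add atoms: none
Why: Carbodiimide (Steglich-type) thioesterification under neutral conditions that leave the ketal intact.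

Step 6
Reactants: 10 S-phenyl 1,4-dioxaspiro[4.5]decane-8-carbothioate; 7 (5S)-5-bromo-6-chloro-6-methylheptan-2-one
Product: 12 spiro-β-lactone: 4-[(3S)-3-bromo-4-chloro-4-methylpentyl]-4-methyloxetan-2-one spiro-fused at C3 to C8 of 1,4-dioxaspiro[4.5]decane (both C4 epimers), via lithium enolate 11 (not isolated)
Conditions: LiN(i-Pr)2, THF, −78 °C; then 7, −78 to 0 °C; aq. NH4Cl
Reagents that add atoms: lithium diisopropylamide, CC(C)N([Li])C(C)C (supplies only the lithium of 11)
Why: Aldol addition of a thioester lithium enolate to a ketone followed by 4-exo-trig displacement of thiophenolate by the tertiary alkoxide, a known one-flask β-lactone synthesis; lactonisation is faster than attack on the hindered secondary bromide. The new C7 centre forms as both epimers, which is harmless because ring B is symmetric and C7 becomes sp2 in step 7.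

Step 7
Reactants: 12 spiro-β-lactone
Product: 13 8-[(5S)-5-bromo-6-chloro-6-methylheptan-2-ylidene]-1,4-dioxaspiro[4.5]decane
Conditions: SiO2, toluene, 90 °C
Reagents that add atoms: none
Why: Thermal [2+2] cycloreversion (decarboxylation) of a fully substituted β-lactone places the tetrasubstituted double bond exactly at C6=C7; the neutral conditions spare the bromochloride and the ketal.

Step 8
Reactants: 13 8-[(5S)-5-bromo-6-chloro-6-methylheptan-2-ylidene]-1,4-dioxaspiro[4.5]decane
Product: 15 (10S)-10-bromo-7,11,11-trimethylspiro[5.5]undec-7-en-3-one, via spiro ketal 14 (not isolated)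
Conditions: (CF3)2CHOH (high dilution), 0 °C to rt; then H2O–THF (HCl formed in situ), rt
Reagents that add atoms: water, O
Why: The fluoroalcohol ionises the tertiary C11–Cl bond with anchimeric help from the antiperiplanar bromine, so the C10 configuration from step 1 is passed on as one configurationally defined C10–C11 bromonium ion, and no free Br+ is present that could attack the more electron-rich tetrasubstituted alkene. The C6=C7 π bond opens the bromonium at C11 with inversion through a chair transition state with bromine equatorial; this closes ring A in a 6-endo mode (both alkene carbons in the new ring) and forms the C6–C11 bond between two fully substituted carbons, and the tertiary C7 cation loses H-8 to give C7=C8. The closest known reaction type is the enantiospecific bromonium polyene cyclisation started by solvolysis of an enantioenriched vicinal bromochloride in a fluoroalcohol, the laboratory copy of the bisabolane-to-chamigrane step. The only stereocentre concerned, C10, is controlled by the bromochloride (retention at C10, since substitution occurs only at C11); C6 becomes the spiro atom but is not yet stereogenic because ring B is symmetric, which is what removes the alkene-geometry problem. Three selectivities are needed: closure through C6 rather than C7 (five-ring), favoured by the chair arrangement of the 1,5-diene; intramolecular capture rather than bromonium transfer between molecules, favoured by dilution in a non-nucleophilic medium; and endocyclic rather than exocyclic proton loss, favoured thermodynamically by the HCl set free. The same HCl hydrolyses ketal 14 to ketone 15 once water is added.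

Step 9
Reactants: 15 (10S)-10-bromo-7,11,11-trimethylspiro[5.5]undec-7-en-3-one
Product: 17 (6R,10S)-10-bromo-7,11,11-trimethylspiro[5.5]undeca-2,7-dien-3-yl trifluoromethanesulfonate, via lithium enolate 16 (not isolated)
Conditions: LiN[CH(Me)Ph]2 (the enantiomer that furnishes (6R)-17; from the C2-symmetric amine and n-BuLi), LiCl, THF, −100 to −78 °C; then PhNTf2, −78 to 0 °C
Reagents that add atoms: lithium bis(1-phenylethyl)amide, CC(N([Li])C(C)c1ccccc1)c1ccccc1 (supplies only the lithium of 16; the SMILES omits the configuration of the amide); N-phenylbis(trifluoromethanesulfonimide), O=S(=O)(N(c1ccccc1)S(=O)(=O)C(F)(F)F)C(F)(F)F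
Why: Group-selective deprotonation of a 4,4-disubstituted cyclohexanone by a chiral lithium amide, then O-triflation of the regio-defined enolate. Removing an axial hydrogen from C2 rather than C4 makes C6 stereogenic (6R); the reagent, not the remote C10 centre, is expected to decide, and the hindered amide should not attack the C10 bromide at −100 °C.

Step 10
Reactants: 17 (6R,10S)-10-bromo-7,11,11-trimethylspiro[5.5]undeca-2,7-dien-3-yl trifluoromethanesulfonate
Product: 18 (6R,10S)-10-bromo-3,7,11,11-tetramethylspiro[5.5]undeca-2,7-diene (10-bromo-α-chamigrene)
Conditions: MeZnCl, Pd(PPh3)4 (cat.), THF, 45 °C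
Reagents that add atoms: methylzinc chloride, C[Zn]Cl
Why: Negishi coupling of an alkenyl triflate; oxidative addition of zerovalent palladium to the C(sp2)–O bond is far faster than to the hindered secondary alkyl bromide, and no stereocentre is involved.

Step 11
Reactants: 18 (6R,10S)-10-bromo-3,7,11,11-tetramethylspiro[5.5]undeca-2,7-diene
Product: 19 (2R,3R,6R,10S)-2,10-dibromo-3-chloro-3,7,11,11-tetramethylspiro[5.5]undec-7-ene (target)
Conditions: Bu4N+ BrCl2−, CH2Cl2, −78 to −40 °C, dark
Reagents that add atoms: tetrabutylammonium dichlorobromate (written as the chloride plus BrCl), CCCC[N+](CCCC)(CCCC)CCCC.[Cl-].ClBr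
Why: Electrophilic anti-bromochlorination with a dichlorobromate salt, which puts Br on the less and Cl on the more substituted alkene carbon. Ring B of 18 should rest in the half-chair with C11 pseudo-equatorial and C7 pseudo-axial, so Br+ goes to the face of C2=C3 opposite C7 and its methyl C14, and chloride collapses at once on tertiary C3 from the C7 side; this gives the trans adduct with Br cis to C11 and Cl cis to C7 (2R,3R). C7=C8 is shielded by C6 and the gem-dimethyl group and should react more slowly.

## Compound list

1 | 3-methylbut-2-en-1-ol (prenol) | CC(C)=CCO | starting material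
2 | (2S)-2-bromo-3-chloro-3-methylbutan-1-ol | OC[C@H](Br)C(C)(C)Cl | intermediate
3 | (2S)-2-bromo-3-chloro-3-methylbutyl trifluoromethanesulfonate | O=S(=O)(OC[C@H](Br)C(C)(C)Cl)C(F)(F)F | intermediate
4 | 2-methylallylmagnesium chloride | CC(=C)C[Mg]Cl | starting material
5 | (5S)-5-bromo-6-chloro-2,6-dimethylhept-1-ene | C=C(C)CC[C@H](Br)C(C)(C)Cl | intermediate
6 | ozonide of 5: 3-[(3S)-3-bromo-4-chloro-4-methylpentyl]-3-methyl-1,2,4-trioxolane | CC1(CC[C@H](Br)C(C)(C)Cl)OCOO1 | intermediate (not isolated)
7 | (5S)-5-bromo-6-chloro-6-methylheptan-2-one | CC(=O)CC[C@H](Br)C(C)(C)Cl | intermediate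
8 | 1,4-dioxaspiro[4.5]decane-8-carboxylic acid | OC(=O)C1CCC2(CC1)OCCO2 | starting material
9 | benzenethiol | Sc1ccccc1 | starting material
10 | S-phenyl 1,4-dioxaspiro[4.5]decane-8-carbothioate | O=C(Sc1ccccc1)C1CCC2(CC1)OCCO2 | intermediate
11 | lithium enolate of 10 | [Li]OC(Sc1ccccc1)=C1CCC2(CC1)OCCO2 | intermediate (not isolated)
12 | spiro-β-lactone: 4-[(3S)-3-bromo-4-chloro-4-methylpentyl]-4-methyloxetan-2-one spiro-fused at C3 to C8 of 1,4-dioxaspiro[4.5]decane (both C4 epimers) | O=C1OC(C)(CC[C@H](Br)C(C)(C)Cl)C12CCC3(CC2)OCCO3 | intermediate
13 | 8-[(5S)-5-bromo-6-chloro-6-methylheptan-2-ylidene]-1,4-dioxaspiro[4.5]decane | CC(CC[C@H](Br)C(C)(C)Cl)=C1CCC2(CC1)OCCO2 | intermediate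
14 | ethylene ketal of (10S)-10-bromo-7,11,11-trimethylspiro[5.5]undec-7-en-3-one | CC1=CC[C@H](Br)C(C)(C)C12CCC3(CC2)OCCO3 | intermediate (not isolated)
15 | (10S)-10-bromo-7,11,11-trimethylspiro[5.5]undec-7-en-3-one | CC1=CC[C@H](Br)C(C)(C)C12CCC(=O)CC2 | intermediate
16 | lithium (6R,10S)-10-bromo-7,11,11-trimethylspiro[5.5]undeca-2,7-dien-3-olate | CC1=CC[C@H](Br)C(C)(C)[C@@]12CCC(O[Li])=CC2 | intermediate (not isolated)
17 | (6R,10S)-10-bromo-7,11,11-trimethylspiro[5.5]undeca-2,7-dien-3-yl trifluoromethanesulfonate | CC1=CC[C@H](Br)C(C)(C)[C@@]12CCC(OS(=O)(=O)C(F)(F)F)=CC2 | intermediate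
18 | (6R,10S)-10-bromo-3,7,11,11-tetramethylspiro[5.5]undeca-2,7-diene (10-bromo-α-chamigrene) | CC1=CC[C@H](Br)C(C)(C)[C@@]12CCC(C)=CC2 | intermediate
19 | (2R,3R,6R,10S)-2,10-dibromo-3-chloro-3,7,11,11-tetramethylspiro[5.5]undec-7-ene (2,10-dibromo-3-chloro-α-chamigrene) | CC1=CC[C@H](Br)C(C)(C)[C@@]12CC[C@@](C)(Cl)[C@H](Br)C2 | target

## Step count and least certain steps

Total step count: 11. Longest linear sequence: 10 steps (1 → 2 → 3 → 5 → 7 → 12 → 13 → 15 → 17 → 18 → 19); step 5 is the one-step side branch to thioester 10.

**Step 8 (key step).**
- Closure could take place through C7 (five-membered ring) instead of C6.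
- A C14 proton could be lost instead of H-8, giving the exocyclic alkene.
- HCl could shift the C6=C7 double bond before ionisation.
- Bromonium transfer between alkene molecules would erode the C10 configuration.
- Fallback: change the terminating group so that C7 is oxygen-bound and C6 is the only nucleophilic carbon. The fallback sets out from 3. The kinetic lithium enolate of 1-(1,4-dioxaspiro[4.5]decan-8-yl)ethan-1-one F1 is alkylated with 3 to give (4S)-4-bromo-5-chloro-5-methyl-1-(1,4-dioxaspiro[4.5]decan-8-yl)hexan-1-one F2. F2 is converted (TMSOTf, Et3N) into the more substituted silyl enol ether F3. Ionisation of F3 in the same fluoroalcohol closes ring A through the enol-ether carbon C6 and gives, after loss of the silyl group, the spiro C7-ketone F4. F4 can enolise only toward C8, so its enol triflate F5 and a Negishi methylation (MeZnCl, Pd(PPh3)4) place C7(Me)=C8 by construction. This returns to the route at 14, which is hydrolysed to 15.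

**Step 11.**
- The bromonium could form reversibly and open by the trans-diaxial path from the C7 face, giving the 2,3-bis-epimer.
- Some attack at C7=C8 is possible.
- Fallback: separate the two bond-forming events. From 18, NBS in aqueous acetone lets solvent water capture the first-formed bromonium at C3 and gives bromohydrin F6. The tertiary alcohol is then replaced by chloride with retention through its chlorosulfite (SOCl2, no base, low temperature), which returns to the route at 19.

**Step 9.**
- The two α-methylene groups may be poorly differentiated: the axial α-hydrogens lie under C7, and the intrinsic bias of the spiro ketone may oppose the amide.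
- The enolate may partly equilibrate before triflation.
- Fallback: enamine catalysis in place of a chiral base. From 15, proline-catalysed α-aminoxylation with nitrosobenzene gives α-anilinooxy ketone F7. MeMgBr/CeCl3 gives tertiary alcohol F8, and N–O cleavage (Zn, AcOH) gives cis-diol F9. Thiocarbonyldiimidazole gives cyclic thiocarbonate F10, and Corey–Winter olefination (P(OMe)3, heat) places the alkene between C2 and C3, which returns to the route at 18.

**Step 3.**
- The Grignard reagent could act as a base (loss of triflic acid toward a vinyl bromide) or attack the vicinal bromochloride at halogen.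
- Chloride could displace the triflate, or the neighbouring bromine could participate.
- Fallback: a soft carbon nucleophile. From 3, the sodium enolate of allyl acetoacetate (THF, 0 °C) gives allyl (4S)-2-acetyl-4-bromo-5-chloro-5-methylhexanoate F11. Palladium-catalysed deallylation–decarboxylation (Pd(OAc)2, PPh3, HCO2H, Et3N) returns to the route at 7.

**Step 6.**
- The hindered enolate could deprotonate ketone 7, and the resulting ketone enolate could close a cyclopropane onto the C–Br carbon.
- Retro-aldol could compete with lactonisation.
- Fallback: make C8–C9 last instead of C6=C7. The isopropylidene ketal 8-(propan-2-ylidene)-1,4-dioxaspiro[4.5]decane F12 (one Wittig step from the parent ketal ketone) is metalated at an allylic methyl (n-BuLi/KOt-Bu) and transmetalated (MgBr2). Coupling with 3 at the CH2 terminus under Li2CuCl4 catalysis returns to the route at 13.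

## Further compounds

F1 | step 8 | 1-(1,4-dioxaspiro[4.5]decan-8-yl)ethan-1-one | CC(=O)C1CCC2(CC1)OCCO2
F2 | step 8 | (4S)-4-bromo-5-chloro-5-methyl-1-(1,4-dioxaspiro[4.5]decan-8-yl)hexan-1-one | O=C(CC[C@H](Br)C(C)(C)Cl)C1CCC2(CC1)OCCO2
F3 | step 8 | trimethylsilyl enol ether of F2 toward the ring carbon | C[Si](C)(C)OC(CC[C@H](Br)C(C)(C)Cl)=C1CCC2(CC1)OCCO2
F4 | step 8 | spiro C7-ketone: (10S)-10-bromo-11,11-dimethylspiro[5.5]undecane-3,7-dione 3-ethylene ketal | O=C1CC[C@H](Br)C(C)(C)C12CCC3(CC2)OCCO3
F5 | step 8 | enol triflate of F4 (C7=C8) | O=S(=O)(OC1=CC[C@H](Br)C(C)(C)C12CCC3(CC2)OCCO3)C(F)(F)F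
F6 | step 11 | (2R,3R,6R,10S)-2,10-dibromo-3,7,11,11-tetramethylspiro[5.5]undec-7-en-3-ol (bromohydrin) | CC1=CC[C@H](Br)C(C)(C)[C@@]12CC[C@@](C)(O)[C@H](Br)C2
F7 | step 9 | 2-(anilinooxy) derivative of 15 (oxygen at C2 cis to C11) | CC1=CC[C@H](Br)C(C)(C)[C@@]12CCC(=O)[C@H](ONc3ccccc3)C2
F8 | step 9 | 2-(anilinooxy)-3-methyl tertiary alcohol from F7 | CC1=CC[C@H](Br)C(C)(C)[C@@]12CC[C@@](O)(C)[C@H](ONc3ccccc3)C2
F9 | step 9 | cis-2,3-diol: 10-bromo-3,7,11,11-tetramethylspiro[5.5]undec-7-ene-2,3-diol | CC1=CC[C@H](Br)C(C)(C)[C@@]12CC[C@@](O)(C)[C@H](O)C2
F10 | step 9 | cyclic thiocarbonate of F9 | CC1=CC[C@H](Br)C(C)(C)[C@@]12CC[C@]3(C)OC(=S)O[C@@H]3C2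
F11 | step 3 | allyl (4S)-2-acetyl-4-bromo-5-chloro-5-methylhexanoate | CC(=O)C(C[C@H](Br)C(C)(C)Cl)C(=O)OCC=C
F12 | step 6 | 8-(propan-2-ylidene)-1,4-dioxaspiro[4.5]decane | CC(C)=C1CCC2(CC1)OCCO2
A1 | alternative 1 | (4S)-4-bromo-3,3-dimethyl-2-methylidenecyclohexan-1-one | C=C1C(=O)CC[C@H](Br)C1(C)C
A2 | alternative 1 | 2-methylbuta-1,3-diene | C=CC(C)=C
A3 | alternative 1 | 10-bromo-3,11,11-trimethylspiro[5.5]undec-2-en-7-one with the target configuration at C6 and C10 | O=C1CC[C@H](Br)C(C)(C)[C@@]12CCC(C)=CC2
A4 | alternative 2 | 6-allyl-3-isobutoxy-5,5-dimethyl-6-(3-methylbut-3-en-1-yl)cyclohex-2-en-1-one (quaternary centre as needed for C6) | CC(C)COC1=CC(=O)[C@](CC=C)(CCC(C)=C)C(C)(C)C1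
A5 | alternative 2 | 9-isobutoxy-3,11,11-trimethylspiro[5.5]undeca-2,8-dien-7-one (metathesis product of A4) | CC(C)COC1=CC(=O)[C@@]2(CC=C(C)CC2)C(C)(C)C1
A6 | alternative 3 | (E)-bisabolene-type bis(bromochloride): trans-2-bromo-1-chloro-1-methyl-4-[(5S)-5-bromo-6-chloro-6-methylheptan-2-ylidene]cyclohexane with ring halogens as in the target | C/C(CC[C@H](Br)C(C)(C)Cl)=C1\C[C@@H](Br)[C@](C)(Cl)CC1
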